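**Retrosynthetic overview** (side chain numbered from the benzylic carbon C1'; the carbinol carbon is C5')
1. Target ⇒ its hydroquinone dimethyl ether; the hydroquinone is unmasked last. No ring is formed anywhere: the benzene ring is bought intact.
2. C5'–C6' ⇒ geminal bis(boronate) + (E)-vinyl iodide, joined by an enantiotopic-group-selective palladium coupling; oxidation of the remaining C–B bond gives the (5'R) alcohol.
3. C4'–C5' ⇒ lithiated CH2(Bpin)2 + allylic bromide. CH2(Bpin)2 acts as a carbonyl-carbon dianion equivalent (boron standing in for oxygen), so the future carbinol carbon is the nucleophile toward two carbon electrophiles.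
4. Allylic bromide ⇐ aryl Grignard + isoprene monoxide (SN2'); vinyl iodide ⇐ (E)-geranylacetone via the terminal alkyne and carboalumination/iodination.

Assumption: 1-bromo-2,5-dimethoxy-3-methylbenzene, isoprene monoxide, CH2(Bpin)2 and (5E)-geranylacetone (≥96 % E) are bought as catalogue compounds.
Assumption: the ligand enantiomer is taken to be the one that gives the (R)-boronate; the first run (Mosher ester check) settles the choice.

**Route**

Step 1
Reactants: 1 1-bromo-2,5-dimethoxy-3-methylbenzene; 2 2-methyl-2-vinyloxirane (isoprene monoxide)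
Product: 4 (E)-4-(2,5-dimethoxy-3-methylphenyl)-2-methylbut-2-en-1-ol, via arylmagnesium bromide 3 (not isolated)
Conditions: Mg turnings, THF, reflux; then CuI (10 mol %), 2, THF, −30 to 0 °C; aq NH4Cl
Reagents that add atoms: none
Why: Copper-catalysed SN2' opening of a vinyl oxirane by an aryl Grignard reagent puts the aryl group on the terminal vinyl carbon and gives the (E)-trisubstituted allylic alcohol as the major isomer (about 9:1 E:Z expected, minor isomer removed by chromatography).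

Step 2
Reactants: 4 (E)-4-(2,5-dimethoxy-3-methylphenyl)-2-methylbut-2-en-1-ol
Product: 5 1-[(E)-4-bromo-3-methylbut-2-enyl]-2,5-dimethoxy-3-methylbenzene
Conditions: PBr3 (0.4 equiv), Et2O, −10 to 0 °C; used crude
Reagents that add atoms: phosphorus tribromide BrP(Br)Br
Why: Bromination of a primary allylic alcohol with PBr3 (SN2 displacement of the bromophosphite) proceeds at low temperature without loss of the (E) geometry.

Step 3
Reactants: 5 1-[(E)-4-bromo-3-methylbut-2-enyl]-2,5-dimethoxy-3-methylbenzene; 6 bis(pinacolato)borylmethane, CH2(Bpin)2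
Product: 8 2,2'-[(E)-5-(2,5-dimethoxy-3-methylphenyl)-3-methylpent-3-ene-1,1-diyl]bis(4,4,5,5-tetramethyl-1,3,2-dioxaborolane), via LiCH(Bpin)2 7 (not isolated)
Conditions: 6 (1.2 equiv), lithium 2,2,6,6-tetramethylpiperidide (1.2 equiv, from 2,2,6,6-tetramethylpiperidine + n-BuLi), THF, 0 °C, 10 min; then 5, 0 °C to rt, 2 h
Reagents that add atoms: none
Why: Alkylation of a boron-stabilised carbanion (lithiated geminal bis(boronate), a formyl-anion equivalent) with a primary allylic bromide is a clean SN2 process that forms C4'–C5'.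

Step 4
Reactants: 9 (5E)-6,10-dimethylundeca-5,9-dien-2-one ((E)-geranylacetone)
Product: 11 (5E)-6,10-dimethylundeca-5,9-dien-1-yne, via enol phosphate 10 (not isolated)
Conditions: LiN(iPr)2 (1.05 equiv), THF, −78 °C; ClP(O)(OEt)2 (1.1 equiv), −78 °C to rt; then LiN(iPr)2 (2.3 equiv), −78 °C to rt; H2O
Reagents that add atoms: none
Why: Negishi methyl ketone to terminal alkyne conversion, in which kinetic deprotonation at the methyl group, trapping as the terminal enol phosphate and base-induced β-elimination leave the (E)-trisubstituted alkene untouched.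

Step 5
Reactants: 11 (5E)-6,10-dimethylundeca-5,9-dien-1-yne
Product: 13 (1E,5E)-1-iodo-2,6,10-trimethylundeca-1,5,9-triene, via alkenyldimethylalane 12 (not isolated)
Conditions: Me3Al (2 equiv), Cp2ZrCl2 (0.25 equiv), CH2Cl2, 0 °C to rt, 12 h; then I2 (1.2 equiv), THF, −30 to 0 °C
Reagents that add atoms: trimethylaluminium C[Al](C)C; iodine II
Why: Negishi zirconium-catalysed carboalumination adds methyl and aluminium syn across the terminal alkyne with methyl on the internal carbon, and iodinolysis of the C–Al bond with retention gives the (E)-iodide.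

Step 6
Reactants: 8 2,2'-[(E)-5-(2,5-dimethoxy-3-methylphenyl)-3-methylpent-3-ene-1,1-diyl]bis(4,4,5,5-tetramethyl-1,3,2-dioxaborolane); 13 (1E,5E)-1-iodo-2,6,10-trimethylundeca-1,5,9-triene
Product: 15 (2E,5R,6E,10E)-1-(2,5-dimethoxy-3-methylphenyl)-3,7,11,15-tetramethylhexadeca-2,6,10,14-tetraen-5-ol, via (R)-allylic pinacol boronate 14 (not isolated)
Conditions: 8 (1.2 equiv), 13 (1.0 equiv), Pd(OAc)2 (5 mol %), TADDOL-derived phosphoramidite ligand (tetra-p-tolyl, P–NMe2; 10 mol %; the antipode that gives (R)-boronate 14), 8 M aq KOH (10 equiv), 1,4-dioxane, rt, 18 h; then THF, 3 M aq NaOH, 30 % H2O2, 0 °C to rt, 2 h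
Reagents that add atoms: hydrogen peroxide OO
Why: Enantiotopic-group-selective Suzuki–Miyaura coupling of a geminal bis(boronate) with a vinyl halide, in which the chiral palladium–phosphoramidite catalyst transmetalates only one of the two enantiotopic Bpin groups so that C5' becomes the (R)-configured allylic boronate with the vinyl (E) geometry retained, and stereoretentive peroxide oxidation of the C–B bond then gives the (R)-alcohol.

Step 7
Reactants: 15 (2E,5R,6E,10E)-1-(2,5-dimethoxy-3-methylphenyl)-3,7,11,15-tetramethylhexadeca-2,6,10,14-tetraen-5-ol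
Product: 17 2-[(2E,5R,6E,10E)-5-hydroxy-3,7,11,15-tetramethylhexadeca-2,6,10,14-tetraenyl]-6-methylbenzene-1,4-diol (CNP0314458.2), via quinone 16 (not isolated)
Conditions: (NH4)2Ce(NO3)6 (2.5 equiv), MeCN/H2O 3:1, 0 °C, 15 min; then EtOAc, excess sat. aq Na2S2O4, rt, 15 min, under argon
Reagents that add atoms: water O
Why: Oxidative demethylation of a para-dimethoxyarene with (NH4)2Ce(NO3)6 (quinone oxygens delivered by water) is fast at 0 °C and spares isolated trisubstituted alkenes and the secondary alcohol, and dithionite reduction of the quinone gives the hydroquinone without touching the stereocentre.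

**Compound list**
1 | 1-bromo-2,5-dimethoxy-3-methylbenzene | COc1cc(C)c(OC)c(Br)c1 | starting material
2 | 2-methyl-2-vinyloxirane (isoprene monoxide, racemic) | C=CC1(C)CO1 | starting material
3 | (2,5-dimethoxy-3-methylphenyl)magnesium bromide | COc1cc(C)c(OC)c([Mg]Br)c1 | intermediate
4 | (E)-4-(2,5-dimethoxy-3-methylphenyl)-2-methylbut-2-en-1-ol | COc1cc(C)c(OC)c(C/C=C(\C)CO)c1 | intermediate
5 | 1-[(E)-4-bromo-3-methylbut-2-enyl]-2,5-dimethoxy-3-methylbenzene | COc1cc(C)c(OC)c(C/C=C(\C)CBr)c1 | intermediate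
6 | bis(pinacolato)borylmethane | CC1(C)OB(CB2OC(C)(C)C(C)(C)O2)OC1(C)C | starting material
7 | [bis(4,4,5,5-tetramethyl-1,3,2-dioxaborolan-2-yl)methyl]lithium | [Li]C(B1OC(C)(C)C(C)(C)O1)B1OC(C)(C)C(C)(C)O1 | intermediate
8 | 2,2'-[(E)-5-(2,5-dimethoxy-3-methylphenyl)-3-methylpent-3-ene-1,1-diyl]bis(4,4,5,5-tetramethyl-1,3,2-dioxaborolane) | COc1cc(C)c(OC)c(C/C=C(\C)CC(B2OC(C)(C)C(C)(C)O2)B2OC(C)(C)C(C)(C)O2)c1 | intermediate
9 | (5E)-6,10-dimethylundeca-5,9-dien-2-one ((E)-geranylacetone) | CC(=O)CC/C=C(\C)CCC=C(C)C | starting material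
10 | diethyl (5E)-6,10-dimethylundeca-1,5,9-trien-2-yl phosphate | C=C(OP(=O)(OCC)OCC)CC/C=C(\C)CCC=C(C)C | intermediate
11 | (5E)-6,10-dimethylundeca-5,9-dien-1-yne | C#CCC/C=C(\C)CCC=C(C)C | intermediate
12 | dimethyl[(1E,5E)-2,6,10-trimethylundeca-1,5,9-trienyl]alane | C[Al](C)/C=C(\C)CC/C=C(\C)CCC=C(C)C | intermediate
13 | (1E,5E)-1-iodo-2,6,10-trimethylundeca-1,5,9-triene | I/C=C(\C)CC/C=C(\C)CCC=C(C)C | intermediate
14 | 2-[(2E,5R,6E,10E)-1-(2,5-dimethoxy-3-methylphenyl)-3,7,11,15-tetramethylhexadeca-2,6,10,14-tetraen-5-yl]-4,4,5,5-tetramethyl-1,3,2-dioxaborolane | CC(C)=CCC/C(C)=C/CC/C(C)=C/[C@H](B1OC(C)(C)C(C)(C)O1)C/C(C)=C/Cc1cc(OC)cc(C)c1OC | intermediate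
15 | (2E,5R,6E,10E)-1-(2,5-dimethoxy-3-methylphenyl)-3,7,11,15-tetramethylhexadeca-2,6,10,14-tetraen-5-ol | CC(C)=CCC/C(C)=C/CC/C(C)=C/[C@H](O)C/C(C)=C/Cc1cc(OC)cc(C)c1OC | intermediate
16 | 2-[(2E,5R,6E,10E)-5-hydroxy-3,7,11,15-tetramethylhexadeca-2,6,10,14-tetraenyl]-6-methylcyclohexa-2,5-diene-1,4-dione | CC(C)=CCC/C(C)=C/CC/C(C)=C/[C@H](O)C/C(C)=C/CC1=CC(=O)C=C(C)C1=O | intermediate
17 | 2-[(2E,5R,6E,10E)-5-hydroxy-3,7,11,15-tetramethylhexadeca-2,6,10,14-tetraenyl]-6-methylbenzene-1,4-diol | CC(C)=CCC/C(C)=C/CC/C(C)=C/[C@H](O)C/C(C)=C/Cc1cc(O)cc(C)c1O | target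

**Totals**
Total step count: 7. Longest linear sequence: 5 (steps 1, 2, 3, 6, 7); the vinyl iodide branch (steps 4, 5) joins at step 6.

**Three steps most likely to fail, with fallbacks**

Risk A, step 6. The coupling has to engage a 2,2-disubstituted vinyl iodide in a polyene. The expected enantiomer ratio is roughly 90:10 to 95:5 and may need upgrading by preparative chiral HPLC. The fallback sets out from 5 and comes back at 15, using a classical masked acyl anion and a reagent-controlled reduction. (2E,6E)-farnesal F1 (bought) is treated with propane-1,3-dithiol and catalytic BF3·OEt2 in CH2Cl2 at −20 °C to give 2-[(1E,5E)-2,6,10-trimethylundeca-1,5,9-trienyl]-1,3-dithiane F2. Deprotonation with n-BuLi (THF, −30 °C) and α-alkylation with 5 gives the 2,2-disubstituted dithiane F3. MeI and CaCO3 in aqueous MeCN unmask the β,γ-unsaturated dienone F4. Reduction with BH3·SMe2 and 10 mol % (S)-1-methyl-3,3-diphenyltetrahydro-1H,3H-pyrrolo[1,2-c][1,3,2]oxazaborole at −30 °C (Corey–Bakshi–Shibata reduction, alkenyl group as the large substituent) gives 15.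

Risk B, step 1. The E:Z ratio and the SN2'/SN2 ratio of the vinyl oxirane opening may be worse than hoped on this ortho-substituted aryl nucleophile. The fallback sets out from 1 and comes back at 4. The Grignard reagent 3 made from 1 is coupled with prenyl bromide F5 (bought) under CuI catalysis in THF at 0 °C to give the prenylarene 2,5-dimethoxy-1-methyl-3-(3-methylbut-2-enyl)benzene F6. Allylic oxidation with catalytic SeO2 and t-BuOOH in CH2Cl2 hydroxylates the (E)-methyl group selectively. Any over-oxidised (E)-4-(2,5-dimethoxy-3-methylphenyl)-2-methylbut-2-enal F7 is returned to 4 with NaBH4 in MeOH.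

Risk C, step 7. (NH4)2Ce(NO3)6 may attack the free allylic alcohol, and the hydroquinone re-oxidises in air. The fallback sets out from 15 and comes back at 17, with the carbinol masked during the oxidation. Ac2O, pyridine and catalytic DMAP give the (5R)-acetate F8. (NH4)2Ce(NO3)6 in MeCN/H2O then gives the quinone acetate F9. Dithionite work-up gives the hydroquinone acetate F10, and K2CO3 in degassed MeOH under argon removes the acetate to give 17.

**Further compounds**
F1 | step 6 | (2E,6E)-farnesal (bought) | CC(C)=CCC/C(C)=C/CC/C(C)=C/C=O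
F2 | step 6 | 2-[(1E,5E)-2,6,10-trimethylundeca-1,5,9-trienyl]-1,3-dithiane | CC(C)=CCC/C(C)=C/CC/C(C)=C/C1SCCCS1
F3 | step 6 | 2-[(E)-4-(2,5-dimethoxy-3-methylphenyl)-2-methylbut-2-enyl]-2-[(1E,5E)-2,6,10-trimethylundeca-1,5,9-trienyl]-1,3-dithiane | CC(C)=CCC/C(C)=C/CC/C(C)=C/C1(C/C(C)=C/Cc2cc(OC)cc(C)c2OC)SCCCS1
F4 | step 6 | (2E,6E,10E)-1-(2,5-dimethoxy-3-methylphenyl)-3,7,11,15-tetramethylhexadeca-2,6,10,14-tetraen-5-one | CC(C)=CCC/C(C)=C/CC/C(C)=C/C(=O)C/C(C)=C/Cc1cc(OC)cc(C)c1OC
F5 | step 1 | 1-bromo-3-methylbut-2-ene (prenyl bromide, bought) | CC(C)=CCBr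
F6 | step 1 | 2,5-dimethoxy-1-methyl-3-(3-methylbut-2-enyl)benzene | COc1cc(C)c(OC)c(CC=C(C)C)c1
F7 | step 1 | (E)-4-(2,5-dimethoxy-3-methylphenyl)-2-methylbut-2-enal | COc1cc(C)c(OC)c(C/C=C(\C)C=O)c1
F8 | step 7 | (2E,5R,6E,10E)-1-(2,5-dimethoxy-3-methylphenyl)-3,7,11,15-tetramethylhexadeca-2,6,10,14-tetraen-5-yl acetate | CC(C)=CCC/C(C)=C/CC/C(C)=C/[C@H](OC(C)=O)C/C(C)=C/Cc1cc(OC)cc(C)c1OC
F9 | step 7 | (2E,5R,6E,10E)-3,7,11,15-tetramethyl-1-(5-methyl-3,6-dioxocyclohexa-1,4-dienyl)hexadeca-2,6,10,14-tetraen-5-yl acetate | CC(C)=CCC/C(C)=C/CC/C(C)=C/[C@H](OC(C)=O)C/C(C)=C/CC1=CC(=O)C=C(C)C1=O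
F10 | step 7 | (2E,5R,6E,10E)-1-(2,5-dihydroxy-3-methylphenyl)-3,7,11,15-tetramethylhexadeca-2,6,10,14-tetraen-5-yl acetate | CC(C)=CCC/C(C)=C/CC/C(C)=C/[C@H](OC(C)=O)C/C(C)=C/Cc1cc(O)cc(C)c1O
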